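(The readings stem from a simulated flask for an exercise, noise included.)

The leftover we want from the green flask at 40 min is the share of its catalyst still working, and a count of half-lives estimates it.

the same everywhere: solid substrate 0.12 M; free catalyst 0.055 mol%
- green: temperature 50 °C; the very flask that is asked about, followed so far
- violet: temperature 45 °C; run made earlier
- flask: temperature 50 °C; time 40 min

| run | time / min | product / % | solid substrate / % |
|---|---|---|---|
| green | 6.00 | 1.8 | 0 |
| green | 12.0 | 4.8 | 0.1 |
| green | 20.0 | 7.8 | 0.1 |
| green | 25.0 | 8.0 | 0 |
| green | 30.0 | 8.3 | 0.2 |
| violet | 6.00 | 1.1 | 0.2 |
| violet | 12.0 | 3.9 | 0 |
| violet | 20.0 | 7.6 | 0.3 |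
| violet | 25.0 | 8.7 | 0.1 |
| violet | 30.0 | 10.2 | 0.1 |

(readings scatter by 0.3 percentage points)

- solid, in amounts per volume of the solution: solid substrate
- what is taken out of product is counted as made
- the numbers in the tables scatter by 0.3 percentage points (one standard deviation)
- at the start none of the solid substrate is in solution
- additions bring no volume worth counting

- ash: at 40 min take out 90% of the product then present, then wait 80 min
- cedar: change nothing and wait 80 min more
- maple: at 40 min add free catalyst, 50.0% of the amount charged, then wait 80 min
- oak: at 40 min raise the temperature by 15 K, then wait 80 min

1. product, in percent of the solid substrate first charged, at 40 min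
2. the option that brings most further product ("none" if no option brings more than 2 percentage points) (ash / cedar / maple / oak / none)
3. product present, with what was taken out counted in, in percent of the solid substrate first charged, after ash
4. product present, with what was taken out counted in, in percent of the solid substrate first charged, after oak

We read the green table down its product column. Between 12.0 min and 20.0 min the green flask gains 3 percentage points, but between 20.0 min and 30.0 min, a longer interval, it gains 0.5 points. The solid column beside it stays within scatter of zero, so by these readings the green flask has 91.5% of the solid substrate charged in solution and unread at 30.0 min, more than the product. We therefore do not read the stall in the green flask as a shortage of material. The violet table adds that the cooler flask reads 10.2% at 30.0 min, above the green 8.3%, which points to a catalyst dying.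

The last green gain is smaller than twice its scatter, so we take a high value for it, 1.3 points. The rate then falls 2.78-fold between the midpoints of the two intervals. If we put that fall down to the catalyst, it gives 6.10 min as our estimate of the deactivation half-life, the time in which the working catalyst halves. At 40 min the green flask has 6.56 of these half-lives behind it, which by our count leaves 1.06% of the catalyst charged working. Ash and oak add no catalyst, while maple adds 50.0% of the catalyst charged, far more than that leftover, so we choose maple.

The forecast says 8.5% (8.1% to 9%), 8.7% after ash, 8.7% after oak, and maple, since “fresh catalyst gives about half the ceiling again”.

The flask gives 9.60%, 9.83% after ash, 9.70% after oak, and maple, worth 11 points against 0.23 points for cedar.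

    solid substrate ⇌ starting material, rate k1*(cs1 - [starting material]) while solid is left; crystals form when [starting material] > cs1 (solubility = 0.100 M, k = 0.0110 s⁻¹)
    free catalyst + intermediate → free catalyst + product (k = 7.30 M⁻¹ s⁻¹, Ea = 48.0 kJ mol⁻¹)
    starting material → intermediate (k = 0.00250 s⁻¹, Ea = 89.0 kJ mol⁻¹)
    starting material ⇌ dormant form (K = 0.550, k = 0.00190 s⁻¹, Ea = 98.0 kJ mol⁻¹, ΔH = −12.0 kJ mol⁻¹)
    free catalyst → spent catalyst (k = 0.00190 s⁻¹, Ea = 99.0 kJ mol⁻¹)
    (constants at 50 °C)

Over the further 80 min our half-life counts 13.1 more halvings. What the count does not show is the pool: at 40.0 min the flask holds 86.7% intermediate, whose half-life by the catalysed step is then 38 h, far longer than those 80 min. Our half-life contains no charge, so the neighbour at the same temperature and loading with 0.048 M of solid substrate again counts 6.56 half-lives and 1.06% of its catalyst working at 40 min. Computed, that neighbour holds 1.05% of its catalyst charged as free catalyst, with 4.50% product and 92.1% intermediate, both in percent of its solid substrate charged.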